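The runs were computed with constants of no real substance.

Late in Saturday's run of this flask the two products parted ways: left-handed product lay flat, reading 49.9% at 30.0 min and 49.5% at 40.0 min, while right-handed product was still rising.

all flasks: left-handed substrate 11 mM; right-handed substrate 11 mM; free catalyst 0.11 mM; racemization catalyst 22 µM; impurity 29 µM

|  | solid reagent | remark | time |
|---|---|---|---|
| Saturday's | 22 mM | the very flask that is asked about, followed so far |  |
| flask | 22.0 mM |  | 4.0 h |

Saturday's run (percent of the left-handed substrate and right-handed substrate together charged)

| time / min | left-handed product / % | right-handed product / % |
|---|---|---|
| 3.00 | 12.7 | 0 |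
| 5.00 | 18.9 | 0.7 |
| 8.00 | 29.8 | 0.7 |
| 12.0 | 38.2 | 0.7 |
| 20.0 | 48.2 | 0.4 |
| 30.0 | 49.9 | 1.5 |
| 40.0 | 49.5 | 2.8 |

(each reading ± 1 percentage point)

- free catalyst is single-handed; left-handed substrate and right-handed substrate are mirror images of each other, charged as a racemate, each of them at the stated concentration
- as a solid, counted per litre of solution: solid reagent
- the numbers in the tables scatter by 1 percentage point (one standard deviation)
- at the start none of the solid reagent is in solution
- an excess is below zero if the other one leads

- left-handed product and right-handed product together, in percent of the left-handed substrate and right-handed substrate charged together, at 4.0 h
- excess of left-handed product over right-handed product in the product at 4.0 h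
- whether the exchange between left-handed substrate and right-handed substrate keeps pace with the reaction: how far the product's excess at 4.0 h gets from its value without exchange to its value with instant exchange (above 80% keeps pace, below 20% hardly takes part, else lags behind)

I kept a ledger of the solid reagent, taking one unit of it for each unit of product, so the budget for this flask was 22.0 mM. The first entry was left-handed product. I booked it at 11 mM, the whole left-handed charge. Its flat readings showed no refill, so I booked nothing for exchange and expected that exchange hardly takes part.

The second entry was right-handed product, and for it I counted turnovers. From 20.0 min to 40.0 min it rose 2.4 percentage points, a rough figure given the scatter of 1 point on each reading. That is 4.80 turnovers per catalyst. Dividing by the time and by the right-handed substrate then present, 10.7 mM, gave my slow turnover number, 1.35 /mM/h: turnovers per catalyst per hour per mM of right-handed substrate. I treated the slow channel as pseudo-first-order, with a rate constant equal to this number times [free catalyst]. Over 4.0 h this gave right-handed product of 22.4%, or 4.93 mM of solid reagent.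

That left 6.07 mM of the budget, so the solid reagent outlasted my reckoning. My books closed at a yield of 72.4% and an excess of 38.1%.

The forecast said 66%, 52% and hardly takes part: “This is plain kinetic resolution.” Its right-handed product of 16 % lay below mine.

This flask gave 72.2% and 38.6%, and the exchange, which hardly takes part, got 0.18% of the way.

    coupling partner + free catalyst + left-handed substrate → free catalyst + left-handed product (k = 10000 /M²/s)
    coupling partner + free catalyst + right-handed substrate → free catalyst + right-handed product (k = 110 /M²/s)
    left-handed substrate + racemization catalyst ⇌ right-handed substrate + racemization catalyst, rate k3*[racemization catalyst]*[left-handed substrate] forward; the back reaction follows from the equilibrium constant (k = 5.50 /M/s)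
    racemization catalyst + impurity → spent catalyst A (k = 1100 /M/s)
    solid reagent ⇌ coupling partner, rate k5*(cs5 - [coupling partner]) while solid is left; crystals form when [coupling partner] > cs5 (solubility = 3.50 mM, k = 0.00970 /s)
    racemization catalyst → spent catalyst B (k = 2.10 × 10⁻⁴ /s)

At 0.157 h in this flask the path to left-handed product used coupling partner 31 times as fast as the path to right-handed product. In this flask, counted in percent of both substrates charged together, left-handed substrate stood at 1.02% after 0.400 h, and right-handed product stood at 22.2% after 4.00 h, against my 22.4%. For a second flask with 0.044 mM of free catalyst, the slow turnover number 1.35 /mM/h gives right-handed product of 10.6%, a yield of 60.6% and an excess of 65.0%. The computed flask gave 60.5% and 65.3%.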